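**Retrosynthetic overview**
1. Target ⇐ acid unmasking of the C14 dimethyl acetal and C15 silyl ether, preceded by acylation of O8 with (2S)-2-methylbutanoic acid.
2. Ten-membered carbocycle (formed second) ⇐ C7–C8 bond by SmI2 ketyl-radical addition of a C8 aldehyde to C7 of a 5R butenolide; loss of methoxide from C13 unveils the methylene lactone and the step sets C7 and C8.
3. Butenolide ring (formed first) ⇐ carbonylative lactonisation of a (Z)-iodoallylic alcohol made by directed hydroalumination/iodination; C6 comes from asymmetric alkynylation of an enal with 3-methoxypropyne.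
4. C3–C4 ⇐ B-alkyl Suzuki coupling of a (Z)-3-iodoallylic alcohol (from butynediol, fixes C4=C5) with a dienol.
5. C1=C10 and C9–C8 ⇐ one-pot carbocupration of 3,3-dimethoxypropyne by a vinylcuprate and trapping with oxirane.

Assumption: germacrane locants are used (lactone O on C6, ring fusion C7, ester on C8, C14 = formyl carbon on C10, C15 = hydroxymethyl carbon on C4, C11–C13 = methylene lactone); 3,3-dimethoxyprop-1-yne is taken as commercial, and (S,S)-ProPhenol is taken to direct Si-face alkynylation (its antipode is used if the sense is the reverse).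

**Step 1**
Reactants: 1 but-2-yne-1,4-diol
Product: 2 4-[(tert-butyldimethylsilyl)oxy]but-2-yn-1-ol
Conditions: NaH (1.0 equiv), THF, 0 °C; TBSCl (1.0 equiv), 0 °C → rt
Reagents that add atoms: tert-butyldimethylsilyl chloride (TBSCl), C[Si](C)(Cl)C(C)(C)C
Why: Monosilylation of a symmetric diol through its sparingly soluble monosodium alkoxide (Williamson-type O-silylation) differentiates the future C6 and C15 oxygens; no stereocentre is involved.

**Step 2**
Reactants: 2 4-[(tert-butyldimethylsilyl)oxy]but-2-yn-1-ol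
Product: 4 (2Z)-4-[(tert-butyldimethylsilyl)oxy]-3-iodobut-2-en-1-ol, via cyclic vinylalanate 3 (not isolated)
Conditions: NaAlH2(OCH2CH2OMe)2 (1.5 equiv), THF, 0 °C → rt; then I2, THF, −78 → 0 °C
Reagents that add atoms: iodine, [I][I]
Why: Alkoxide-directed trans-hydroalumination of the propargylic alcohol delivers hydride to C5 and aluminium to C4 inside a five-membered alanate, and iodinolysis with retention gives the iodide cis to C6, which fixes the C4=C5 geometry of the target.

**Step 3**
Reactants: 5 vinylmagnesium bromide (2 equiv), 6 3,3-dimethoxyprop-1-yne (2 equiv), 7 oxirane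
Product: 10 (3E)-3-(dimethoxymethyl)hexa-3,5-dien-1-ol, via bromomagnesium divinylcuprate 8 (not isolated), via bromomagnesium bis(dienyl)cuprate 9 (not isolated)
Conditions: CuBr·SMe2 (1 equiv), Et2O, −45 °C; 6, −45 → −25 °C; then 7 (excess), −25 → 0 °C; aq. NH4Cl
Reagents that add atoms: none
Why: Normant–Alexakis syn-carbocupration of the acetylenic acetal puts the vinyl group on the terminal carbon (C1) and copper on the acetal-bearing carbon (C10), and opening of oxirane by the alkenylcuprate with retention places the C9–C8 arm cis to the vinyl group, which is the C1=C10 geometry of the target.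

**Step 4**
Reactants: 10 (3E)-3-(dimethoxymethyl)hexa-3,5-dien-1-ol, 4 (2Z)-4-[(tert-butyldimethylsilyl)oxy]-3-iodobut-2-en-1-ol
Product: 12 (2E,6E)-3-{[(tert-butyldimethylsilyl)oxy]methyl}-7-(dimethoxymethyl)nona-2,6-diene-1,9-diol, via B-alkyl-9-BBN adduct 11 (not isolated)
Conditions: 9-BBN-H (2.2 equiv), THF, 0 °C → rt; then 4, PdCl2(dppf) (5 mol %), AsPh3, Cs2CO3, DMF/H2O, rt
Reagents that add atoms: none
Why: 9-BBN hydroborates only the terminal vinyl CH2 of the diene (the second equivalent is taken up by the hydroxyl), and the B-alkyl Suzuki–Miyaura coupling joins C3 to C4 with retention of the iodide geometry.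

**Step 5**
Reactants: 12 (2E,6E)-3-{[(tert-butyldimethylsilyl)oxy]methyl}-7-(dimethoxymethyl)nona-2,6-diene-1,9-diol
Product: 13 (2E,6E)-3-{[(tert-butyldimethylsilyl)oxy]methyl}-7-(dimethoxymethyl)-9-hydroxynona-2,6-dienal
Conditions: MnO2 (15 equiv), CH2Cl2, rt
Reagents that add atoms: none
Why: MnO2 oxidises only the allylic C6 carbinol and leaves the homoallylic C8 alcohol, the acetal and the silyl ether alone, and its neutral surface does not isomerise the enal.

**Step 6**
Reactants: 13 (2E,6E)-3-{[(tert-butyldimethylsilyl)oxy]methyl}-7-(dimethoxymethyl)-9-hydroxynona-2,6-dienal, 14 3-methoxyprop-1-yne (3 equiv)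
Product: 16 (4R,5E,9E)-6-{[(tert-butyldimethylsilyl)oxy]methyl}-10-(dimethoxymethyl)-1-methoxydodeca-5,9-dien-2-yne-4,12-diol, via alkynyl(methyl)zinc 15 (not isolated)
Conditions: Me2Zn (3.5 equiv), (S,S)-ProPhenol [2,6-bis{[(2S)-2-(hydroxydiphenylmethyl)pyrrolidin-1-yl]methyl}-4-methylphenol] (20 mol %), Ph3P=O (40 mol %), toluene, 0 → 4 °C
Reagents that add atoms: none
Why: The dinuclear zinc–ProPhenol asymmetric alkynylation, a method suited to α,β-unsaturated aldehydes, adds the alkynylzinc to the Si face of the enal and sets C6 as R under ligand control, the remote hydroxyl being carried as its zinc alkoxide.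

**Step 7**
Reactants: 16 (4R,5E,9E)-6-{[(tert-butyldimethylsilyl)oxy]methyl}-10-(dimethoxymethyl)-1-methoxydodeca-5,9-dien-2-yne-4,12-diol
Product: 18 (2Z,4R,5E,9E)-6-{[(tert-butyldimethylsilyl)oxy]methyl}-10-(dimethoxymethyl)-2-iodo-1-methoxydodeca-2,5,9-triene-4,12-diol, via cyclic vinylalanate 17 (not isolated)
Conditions: NaAlH2(OCH2CH2OMe)2 (3.5 equiv), THF, 0 °C → rt; then I2, THF, −78 °C
Reagents that add atoms: iodine, [I][I]
Why: The C6 alkoxide directs trans-hydroalumination (hydride to C7, aluminium to C11; the C13 methyl ether cannot direct), and iodinolysis with retention gives the C11 iodide cis to C6 as needed for lactonisation, without touching the C6 stereocentre.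

**Step 8**
Reactants: 18 (2Z,4R,5E,9E)-6-{[(tert-butyldimethylsilyl)oxy]methyl}-10-(dimethoxymethyl)-2-iodo-1-methoxydodeca-2,5,9-triene-4,12-diol
Product: 19 (5R)-5-[(1E,5E)-2-{[(tert-butyldimethylsilyl)oxy]methyl}-6-(dimethoxymethyl)-8-hydroxyocta-1,5-dien-1-yl]-3-(methoxymethyl)furan-2(5H)-one
Conditions: PdCl2(PPh3)2 (5 mol %), CO (1 atm), K2CO3, THF, rt
Reagents that add atoms: carbon monoxide, [C-]#[O+]
Why: Oxidative addition of zerovalent palladium to the vinyl iodide, CO insertion and capture of the acylpalladium by the cis-disposed C6 hydroxyl (carbonylative lactonisation) close the butenolide, and the mild heterogeneous base spares the acidic C6–H stereocentre.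

**Step 9**
Reactants: 19 (5R)-5-[(1E,5E)-2-{[(tert-butyldimethylsilyl)oxy]methyl}-6-(dimethoxymethyl)-8-hydroxyocta-1,5-dien-1-yl]-3-(methoxymethyl)furan-2(5H)-one
Product: 20 (5R)-5-[(1E,5E)-2-{[(tert-butyldimethylsilyl)oxy]methyl}-6-(dimethoxymethyl)-8-oxoocta-1,5-dien-1-yl]-3-(methoxymethyl)furan-2(5H)-one
Conditions: Dess–Martin periodinane (1.3 equiv), pyridine (3 equiv), CH2Cl2, 0 °C; used at once
Reagents that add atoms: none
Why: Buffered Dess–Martin oxidation converts the primary C8 alcohol into the β,γ-unsaturated aldehyde without acid or base strong enough to conjugate it or to epimerise C6.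

**Step 10**
Reactants: 20 (5R)-5-[(1E,5E)-2-{[(tert-butyldimethylsilyl)oxy]methyl}-6-(dimethoxymethyl)-8-oxoocta-1,5-dien-1-yl]-3-(methoxymethyl)furan-2(5H)-one
Product: 22 (3aR,4R,6E,10E,11aR)-10-{[(tert-butyldimethylsilyl)oxy]methyl}-6-(dimethoxymethyl)-4-hydroxy-3-methylidene-3a,4,5,8,9,11a-hexahydrocyclodeca[b]furan-2(3H)-one, via cyclized samarium enolate 21 (not isolated)
Conditions: SmI2 (2.5 equiv), THF, 2 mM (slow addition of 20), no HMPA, −78 °C → rt; pH 7 buffer
Reagents that add atoms: none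
Why: Proposed new method: single-electron reduction of the C8 aldehyde gives a trivalent-samarium ketyl radical that adds to C7 of the butenolide anti to the C6 side chain (trans lactone, C7 R), in a transition state where samarium bridges the ketyl oxygen and the lactone carbonyl and the C9 chain lies away from the C13 substituent (C8 R); the ester radical is reduced to enolate 21, which expels methoxide (E1cB) to give the exocyclic methylene; the closest known reaction type is the SmI2 ketyl–olefin reductive coupling of aldehydes with unsaturated esters and butenolides, here extended to a ten-membered ring closure with β-alkoxide loss.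

**Step 11**
Reactants: 22 (3aR,4R,6E,10E,11aR)-10-{[(tert-butyldimethylsilyl)oxy]methyl}-6-(dimethoxymethyl)-4-hydroxy-3-methylidene-3a,4,5,8,9,11a-hexahydrocyclodeca[b]furan-2(3H)-one, 23 (2S)-2-methylbutanoic acid
Product: 25 (3aR,4R,6E,10E,11aR)-10-{[(tert-butyldimethylsilyl)oxy]methyl}-6-(dimethoxymethyl)-3-methylidene-2-oxo-2,3,3a,4,5,8,9,11a-octahydrocyclodeca[b]furan-4-yl (2S)-2-methylbutanoate, via O-acylisourea 24 (not isolated)
Conditions: DCC (1.5 equiv), DMAP (0.3 equiv), CH2Cl2, 0 °C → rt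
Reagents that add atoms: none
Why: Steglich esterification acylates the secondary hydroxyl with retention at C8 and, having no ketene pathway, does not racemise the (S)-2-methylbutanoyl centre.

**Step 12**
Reactants: 25 (3aR,4R,6E,10E,11aR)-10-{[(tert-butyldimethylsilyl)oxy]methyl}-6-(dimethoxymethyl)-3-methylidene-2-oxo-2,3,3a,4,5,8,9,11a-octahydrocyclodeca[b]furan-4-yl (2S)-2-methylbutanoate
Product: 26 (3aR,4R,6E,10E,11aR)-6-formyl-10-(hydroxymethyl)-3-methylidene-2-oxo-2,3,3a,4,5,8,9,11a-octahydrocyclodeca[b]furan-4-yl (2S)-2-methylbutanoate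
Conditions: AcOH/THF/H2O (3:1:1), rt
Reagents that add atoms: water, O
Why: Mild aqueous acid hydrolyses the α,β-unsaturated dimethyl acetal to the C14 enal and cleaves the primary silyl ether in one operation, under conditions that the ester, the allylic lactone and the exocyclic methylene tolerate, so no stereocentre is touched.

**Compound list**
1 | but-2-yne-1,4-diol | OCC#CCO | starting material
2 | 4-[(tert-butyldimethylsilyl)oxy]but-2-yn-1-ol | OCC#CCO[Si](C)(C)C(C)(C)C | intermediate
3 | sodium cyclic vinylalanate of 2 (Al bonded to the alkoxide O and to C3, two 2-methoxyethoxy ligands) | [Na+].COCCO[Al-]1(OCCOC)OCC=C1CO[Si](C)(C)C(C)(C)C | intermediate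
4 | (2Z)-4-[(tert-butyldimethylsilyl)oxy]-3-iodobut-2-en-1-ol | OC/C=C(\I)CO[Si](C)(C)C(C)(C)C | intermediate
5 | vinylmagnesium bromide | C=C[Mg]Br | starting material
6 | 3,3-dimethoxyprop-1-yne | C#CC(OC)OC | starting material
7 | oxirane | C1CO1 | starting material
8 | bromomagnesium divinylcuprate | C=C[Cu-]C=C.[Mg+]Br | intermediate
9 | bromomagnesium bis[(1Z)-1-(dimethoxymethyl)buta-1,3-dien-1-yl]cuprate | COC(OC)/C([Cu-]/C(C(OC)OC)=C\C=C)=C/C=C.[Mg+]Br | intermediate
10 | (3E)-3-(dimethoxymethyl)hexa-3,5-dien-1-ol | C=C/C=C(\CCO)C(OC)OC | intermediate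
11 | 9-[(3E)-4-(dimethoxymethyl)-6-(9-borabicyclo[3.3.1]nonan-9-yloxy)hex-3-en-1-yl]-9-borabicyclo[3.3.1]nonane | COC(OC)C(/CCOB1C2CCCC1CCC2)=C/CCB1C2CCCC1CCC2 | intermediate
12 | (2E,6E)-3-{[(tert-butyldimethylsilyl)oxy]methyl}-7-(dimethoxymethyl)nona-2,6-diene-1,9-diol | OC/C=C(/CO[Si](C)(C)C(C)(C)C)CC/C=C(\CCO)C(OC)OC | intermediate
13 | (2E,6E)-3-{[(tert-butyldimethylsilyl)oxy]methyl}-7-(dimethoxymethyl)-9-hydroxynona-2,6-dienal | O=C/C=C(/CO[Si](C)(C)C(C)(C)C)CC/C=C(\CCO)C(OC)OC | intermediate
14 | 3-methoxyprop-1-yne | COCC#C | starting material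
15 | methyl(3-methoxyprop-1-yn-1-yl)zinc | COCC#C[Zn]C | intermediate
16 | (4R,5E,9E)-6-{[(tert-butyldimethylsilyl)oxy]methyl}-10-(dimethoxymethyl)-1-methoxydodeca-5,9-dien-2-yne-4,12-diol | COCC#C[C@H](O)/C=C(/CO[Si](C)(C)C(C)(C)C)CC/C=C(\CCO)C(OC)OC | intermediate
17 | disodium cyclic vinylalanate of 16 (Al bonded to the C4 oxygen and to C2; remote alkoxide) | [Na+].[Na+].COCCO[Al-]1(OCCOC)O[C@H](/C=C(/CO[Si](C)(C)C(C)(C)C)CC/C=C(\CC[O-])C(OC)OC)C=C1COC | intermediate
18 | (2Z,4R,5E,9E)-6-{[(tert-butyldimethylsilyl)oxy]methyl}-10-(dimethoxymethyl)-2-iodo-1-methoxydodeca-2,5,9-triene-4,12-diol | COC/C(I)=C/[C@H](O)/C=C(/CO[Si](C)(C)C(C)(C)C)CC/C=C(\CCO)C(OC)OC | intermediate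
19 | (5R)-5-[(1E,5E)-2-{[(tert-butyldimethylsilyl)oxy]methyl}-6-(dimethoxymethyl)-8-hydroxyocta-1,5-dien-1-yl]-3-(methoxymethyl)furan-2(5H)-one | COCC1=C[C@H](OC1=O)/C=C(/CO[Si](C)(C)C(C)(C)C)CC/C=C(\CCO)C(OC)OC | intermediate
20 | (5R)-5-[(1E,5E)-2-{[(tert-butyldimethylsilyl)oxy]methyl}-6-(dimethoxymethyl)-8-oxoocta-1,5-dien-1-yl]-3-(methoxymethyl)furan-2(5H)-one | COCC1=C[C@H](OC1=O)/C=C(/CO[Si](C)(C)C(C)(C)C)CC/C=C(\CC=O)C(OC)OC | intermediate
21 | cyclized bis(diiodosamarium) lactone enolate and C8 alkoxide, C13 methoxy still in place | COCC1=C(O[Sm](I)I)O[C@@H]2/C=C(/CO[Si](C)(C)C(C)(C)C)CC/C=C(/C(OC)OC)C[C@@H](O[Sm](I)I)[C@@H]12 | intermediate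
22 | (3aR,4R,6E,10E,11aR)-10-{[(tert-butyldimethylsilyl)oxy]methyl}-6-(dimethoxymethyl)-4-hydroxy-3-methylidene-3a,4,5,8,9,11a-hexahydrocyclodeca[b]furan-2(3H)-one | C=C1C(=O)O[C@@H]2/C=C(/CO[Si](C)(C)C(C)(C)C)CC/C=C(/C(OC)OC)C[C@@H](O)[C@@H]12 | intermediate
23 | (2S)-2-methylbutanoic acid | CC[C@H](C)C(=O)O | starting material
24 | N,N'-dicyclohexyl-O-[(2S)-2-methylbutanoyl]isourea | CC[C@H](C)C(=O)OC(=NC1CCCCC1)NC1CCCCC1 | intermediate
25 | (3aR,4R,6E,10E,11aR)-10-{[(tert-butyldimethylsilyl)oxy]methyl}-6-(dimethoxymethyl)-3-methylidene-2-oxo-2,3,3a,4,5,8,9,11a-octahydrocyclodeca[b]furan-4-yl (2S)-2-methylbutanoate | C=C1C(=O)O[C@@H]2/C=C(/CO[Si](C)(C)C(C)(C)C)CC/C=C(/C(OC)OC)C[C@@H](OC(=O)[C@@H](C)CC)[C@@H]12 | intermediate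
26 | (3aR,4R,6E,10E,11aR)-6-formyl-10-(hydroxymethyl)-3-methylidene-2-oxo-2,3,3a,4,5,8,9,11a-octahydrocyclodeca[b]furan-4-yl (2S)-2-methylbutanoate | C=C1C(=O)O[C@@H]2/C=C(/CO)CC/C=C(/C=O)C[C@@H](OC(=O)[C@@H](C)CC)[C@@H]12 | target

**Totals**
Total step count: 12. Longest linear sequence: 11 steps (steps 1, 2, 4–12); step 3 is a one-step side branch.

**Steps most likely to fail**

Step 10. The ten-membered ring closure is unprecedented in this form. The C8 configuration rests on a chelation and strain argument, and the trivalent-samarium C8 alkoxide could also translactonise. The fallback answers the case in which the closure mainly gives the wrong C8 configuration. It sets out from 20, which is cyclised as before, and the C8-epimeric alcohol (3aR,4S,6E,10E,11aR)-10-{[(tert-butyldimethylsilyl)oxy]methyl}-6-(dimethoxymethyl)-4-hydroxy-3-methylidene-3a,4,5,8,9,11a-hexahydrocyclodeca[b]furan-2(3H)-one F1 is isolated. The retentive Steglich acylation is then replaced by a Mitsunobu esterification with 23 (PPh3, diisopropyl azodicarboxylate, toluene, 0 °C), which inverts C8 and comes back to the route at 25.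

Step 3. The α-acetal alkenylcuprate may open oxirane sluggishly or lose methoxide to an alkoxyallene before it is trapped. The fallback sets out from 5 and 6: cuprate 9 is formed as before but quenched with I2 to give the isolable (3Z)-4-iodo-5,5-dimethoxypenta-1,3-diene F2. Iodine–lithium exchange (t-BuLi, Et2O, −78 °C) then gives the α-lithiated acrolein-acetal type vinyllithium, which opens 7 with retention and comes back to the route at 10. This separates the geometry-setting carbometalation from the C9–C10 bond formation and replaces the copper nucleophile by a more reactive lithium one.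

Step 6. The catalytic alkynylation may give low selectivity, or the wrong sense, on a β,β-disubstituted enal that carries a free hydroxyl. The fallback sets out from 13. Addition of the bromomagnesium acetylide of 14 (from EtMgBr, THF, −40 °C) gives racemic (5E,9E)-6-{[(tert-butyldimethylsilyl)oxy]methyl}-10-(dimethoxymethyl)-1-methoxydodeca-5,9-dien-2-yne-4,12-diol F3. MnO2 oxidises only the doubly activated C4 carbinol to (5E,9E)-6-{[(tert-butyldimethylsilyl)oxy]methyl}-10-(dimethoxymethyl)-12-hydroxy-1-methoxydodeca-5,9-dien-2-yn-4-one F4. Reduction with (R)-Alpine-borane [B-isopinocampheyl-9-BBN from (+)-α-pinene], in which the alkynyl group acts as the small substituent, gives the R carbinol and comes back to the route at 16.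

**Further compounds**
F1 | step 10 | (3aR,4S,6E,10E,11aR)-10-{[(tert-butyldimethylsilyl)oxy]methyl}-6-(dimethoxymethyl)-4-hydroxy-3-methylidene-3a,4,5,8,9,11a-hexahydrocyclodeca[b]furan-2(3H)-one | C=C1C(=O)O[C@@H]2/C=C(/CO[Si](C)(C)C(C)(C)C)CC/C=C(/C(OC)OC)C[C@H](O)[C@@H]12
F2 | step 3 | (3Z)-4-iodo-5,5-dimethoxypenta-1,3-diene | C=C/C=C(\I)C(OC)OC
F3 | step 6 | racemic (5E,9E)-6-{[(tert-butyldimethylsilyl)oxy]methyl}-10-(dimethoxymethyl)-1-methoxydodeca-5,9-dien-2-yne-4,12-diol | COCC#CC(O)/C=C(/CO[Si](C)(C)C(C)(C)C)CC/C=C(\CCO)C(OC)OC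
F4 | step 6 | (5E,9E)-6-{[(tert-butyldimethylsilyl)oxy]methyl}-10-(dimethoxymethyl)-12-hydroxy-1-methoxydodeca-5,9-dien-2-yn-4-one | COCC#CC(=O)/C=C(/CO[Si](C)(C)C(C)(C)C)CC/C=C(\CCO)C(OC)OC
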